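## Analysis of the target

The target 20 is a C30 hydrocarbon built from two identical drim-8-ene units joined through C11–C11'. Drimane numbering is used for each half: C1–C10 form the decalin, C4 carries the gem-dimethyl group, C5 is the ring-fusion CH, C10 the methyl-bearing ring-fusion carbon, C8=C9 the ring B alkene with a methyl group (C12) on C8 and the tether carbon C11 on C9; primes mark the second half. There are four stereocentres, C5, C10, C5' and C10', all (S). In each half 5-H is α and the C10 methyl group β (trans-decalin), and both halves have the same absolute sense, so the molecule is C2-symmetric and an error in one half gives a diastereomer. The molecule has no heteroatom. Its only functional groups are two tetrasubstituted alkenes, which are inert to most reagents but migrate under acid toward C7 or the exocyclic position, so their position has to be fixed by construction and strong acid avoided late. The difficulties are the quaternary C10 directly bonded to the tetrasubstituted alkene carbon C9, the need to create it twice with the same configuration, the trans relation of 5-H to the C10 methyl next to the 4,4-dimethyl group, and the fact that every auxiliary function must be removed again. The plan rests on two structural features. The six central carbons C8–C9–C11–C11'–C9'–C8' are the carbon chain of adipic acid. Ring A maps onto ketoisophorone, with C10 as its methyl-bearing alkene carbon, C1 the other alkene carbon, C2 the unhindered carbonyl, C4 the CMe2 carbon and C5 the hindered carbonyl. An O–C2–C1=C10 allylic unit can therefore pass the configuration of a C2 carbinol to C10 by a [3,3] shift of an adipate-derived ketene acetal.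

## Retrosynthetic reasoning

20 from 19. The last operation only saturates C6=C7 of the ring B diene in 19. It is placed last because the C6=C7 bond is what guarantees the position of C8=C9 (see next paragraph), and a concerted hydrogen-transfer reduction can remove it without touching or moving the tetrasubstituted alkene.

19 from 18 and 16. The C8–C12 bond is cut: the methyl group is brought in by cross-coupling of the dienyl triflate 18 with a methyl nucleophile. The triflate comes from the enone 16 by α'-deprotonation. A saturated C8 ketone would enolise toward the C7 methylene and give the wrong alkene. In 16 C7 is sp2, so only the C9 hydrogen can be removed and the enol double bond must be C8=C9.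

16 from 14, 13 and 12. The enone 16 arises by dehydrogenation of the saturated trans-decalone 14 through its kinetic C7 enol ether. 14 comes from the β,γ-unsaturated ketone 13 by hydrogenation, which sets 5-H on the α face opposite the C10 methyl group. 13 comes from the tertiary alcohol 12 by dehydration, for which C6 offers the only hydrogens. This order (dehydrate, hydrogenate, then functionalise C8) keeps a C5=C6 bond and a C8 enolate from ever coexisting, since together they would form a linear dienolate and misplace the alkene.

12 from 11, 9 and 10. Ring B is opened at C5–C6: a reductive ketyl–olefin closure joins the hindered C5 carbonyl to the terminal carbon of a vinyl ketone. The C7–C8 bond of the bis(vinyl ketone) 11 is cut next, leading to the bis(N-methoxy-N-methylamide) 9 and vinylmagnesium bromide 10. The amide 9 is the activated form of the diacid 7. C5 cannot enolise, so it can only serve as an electrophile or radical precursor, which is why the two missing carbons are attached at C8 first.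

7 from 4. Both C9–C10 bonds are cut at once. In the forward direction the diester 4 is converted into its bis(silyl ketene acetal), and two [3,3] shifts form C9–C10 and C9'–C10' with transfer of configuration from the C2 and C2' carbinol carbons to the quaternary C10 and C10'. This is the only point at which the absolute configuration of the skeleton is created. The cut is made here because it delivers the whole six-carbon centre between two quaternary stereocentres of the same sense in one operation, and leaves the C8 carboxyl groups and C5 carbonyls as handles for ring B.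

4 from 2, 3 and 1. The ester bonds are cut to the (S)-alcohol 2 and adipoyl chloride 3. 2 comes from ketoisophorone 1 by enantioselective reduction of its unhindered carbonyl. Two reliable steps thus reach the rearrangement substrate.

## Alternatives that were turned down

Alternative 1: Both decalins are disconnected at C5–C10 and C6–C7, back to a C2-symmetric open-chain precursor in which each half carries an enal (C5=C6) tethered to a diene (C10=C9–C8=C7). In the forward direction a chiral imidazolidinone salt activates each enal as its iminium ion, and two intramolecular Diels–Alder reactions give 11,11'-bi(drim-8-ene)-6,6'-dicarbaldehyde A1. In its favour, the step closes all four rings, sets C5 and C10 together, and places C8=C9 by the cycloaddition itself. On ring construction and on alkene placement it is stronger than the chosen route, which closes no ring in its key step and needs steps 9 to 12 to place the alkene. Against it: the diene terminus C10 is fully substituted, so one substituent must point inward in the reactive s-cis conformer. The dienophile carbon C5 is attached to the quaternary C4, so the C5–C10 bond would join two carbons that are each flanked by full substitution. The configuration at C10 depends on the geometry of an acyclic tetrasubstituted C9=C10 alkene that would have to be made stereodefined twice. Two formyl groups would have to be excised afterwards. The chosen route instead draws its configuration from one catalytic ketone reduction and passes it on intramolecularly, so the congested bond formation needs no reagent control.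

Alternative 2: The C9–C11 and C9'–C11' bonds are cut, leading to two molecules of the trans-fused 11-nordriman-9-one A3 and a doubly metalated two-carbon alkyne unit. The forward step is a twofold carbonyl addition, assisted by a cerium salt, that gives 1,2-bis(9-hydroxy-11-nordriman-9-yl)ethyne A2. In its favour: it is the most convergent plan, the decalin stereocentres arrive with the ketone, and the step count is lower than in the chosen route; on these points it is the stronger plan. Against it: the C9 carbonyl lies between the quaternary C10 and the methyl-bearing, enolisable C8, so the second addition (by an alkynyl alkoxide) is doubtful. The alkyne must then be saturated and two tertiary alcohols eliminated toward C8 and not toward C11, without the acid-promoted rearrangements typical of propargylic carbinols and without shifting the alkene to C7. The ketone A3 has to be secured in enantiopure form by a synthesis of its own. The chosen route fixes the alkene by the regiochemistry of an enolate that has no alternative, and makes its own stereocentres from an achiral commodity chemical, at the price of convergence.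

Alternative 3: Ring A of each half is disconnected at C1–C10 and C4–C5, back to the bis-enone 3,3'-(ethane-1,2-diyl)bis(2,4-dimethylcyclohex-2-en-1-one) A5 and a four-carbon vinyl ketone. Under base with a cinchona-derived ammonium salt each enone would react as its extended dienolate at C10, and aldol condensation onto the C5 carbonyl would close ring A and leave the alkene at C8=C9, giving the bis-enone A4. In its favour: C10 and the C8=C9 alkene are set together, and the follow-up (deconjugative dimethylation at C4, hydrogenation to 5α-H, removal of the C3 carbonyl) is classical decalin chemistry. On alkene placement it is at least as strong as the chosen route. Against it: enantioselective alkylation at a fully substituted dienolate carbon must be both α-regioselective and highly face-selective at two sites, and each shortfall produces the meso-type diastereomer. The gem-dimethyl groups and the C3 deoxygenation add roughly as many steps as the chosen route spends on ring B. The chosen route takes its stereocentre from a reduction of established selectivity and a stereospecific rearrangement, so its open question is chemoselectivity and not enantioselectivity, and the gem-dimethyl groups come with the starting material.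

Key step: step 3

Remark on step 1: the (S,S)-configured ruthenium catalyst is taken to give the (S)-carbinol, as it does with aryl and alkenyl ketones; should the sense be opposite, the (R,R)-catalyst is used.

Remark on epimers: C9 and C9' (steps 3 to 9) and the C5 carbinol carbons of 12 are carried as mixtures of epimers, because all of these centres become sp2 or are reset before the end.

## Route

Step 1
Reactants: 1 ketoisophorone (2,6,6-trimethylcyclohex-2-ene-1,4-dione)
Product: 2 (4S)-4-hydroxy-2,6,6-trimethylcyclohex-2-en-1-one
Conditions: RuCl(p-cymene)[(S,S)-TsDPEN] (0.5 mol %), HCO2H–Et3N (5:2), CH2Cl2, 25 °C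
Reagents that add atoms: none
Why: Noyori asymmetric transfer hydrogenation; only the C4 carbonyl (drimane C2) is accessible, the other being flanked by the CMe2 carbon and the methyl-bearing alkene carbon, and the catalyst distinguishes the alkenyl flank from the CH2 flank to set the (S)-carbinol.

Step 2
Reactants: 2 (4S)-4-hydroxy-2,6,6-trimethylcyclohex-2-en-1-one (2.1 equiv); 3 adipoyl chloride (1.0 equiv)
Product: 4 bis[(1S)-3,5,5-trimethyl-4-oxocyclohex-2-en-1-yl] hexanedioate
Conditions: pyridine, DMAP (cat.), CH2Cl2, 0 → 25 °C
Reagents that add atoms: none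
Why: Twofold DMAP-catalysed acylation of a secondary alcohol by a diacid dichloride; the carbinol C–O bond is not touched, so the (S) configuration is retained, and pyridine is used instead of a trialkylamine so that 3 is not converted into a ketene.

Step 3
Reactants: 4 bis[(1S)-3,5,5-trimethyl-4-oxocyclohex-2-en-1-yl] hexanedioate
Product: 7 2,5-bis[(1R)-1,5,5-trimethyl-6-oxocyclohex-2-en-1-yl]hexanedioic acid, via bis(silyl ketene acetal) 5 (not isolated), via bis(trimethylsilyl ester) 6 (not isolated)
Conditions: LiN(SiMe3)2 (2.6 equiv), Me3SiCl–Et3N (6 equiv), THF–toluene, −78 → 25 °C, then 80 °C; 1 M HCl work-up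
Reagents that add atoms: none
Why: LiN(SiMe3)2 removes one α-hydrogen from each ester and the Me3SiCl already present traps each enolate as the silyl ketene acetal 5. On warming, each O–C8(=C9) unit undergoes a concerted [3,3]-sigmatropic shift, the Ireland–Claisen rearrangement of a cyclohex-2-enyl ester being the closest known reaction type; this forms C9–C10, breaks C2–O and moves the ring alkene to C1=C2. No ring is closed. C10 and C10' are controlled by the C2 and C2' carbinol configuration, because the six-membered transition state can only span one face of the ring: C9 arrives on the α face that carried oxygen and the methyl group ends up β in both halves, while C9 and C9' form without control and are later made sp2. The first selectivity needed is ester α-deprotonation over deprotonation at the γ position (C2–H) of the enone and over attack at the ring carbonyl; C4 is quaternary and offers no α' hydrogen, the C5 carbonyl is shielded by its two fully substituted neighbours, and the ester α-hydrogens sit on an unhindered chain. The second is the [3,3] shift over conjugate closure of C9 onto C1, which is served by silylating the enolate as it forms and heating the neutral ketene acetal in a medium of low polarity without Lewis acid. The acyl group on the receiving alkene carbon slows the shift, hence the heating, and the gain of the silyl ester carbonyl outweighs the loss of enone conjugation. Acidic work-up hydrolyses the bis(silyl ester) 6 to 7.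

Step 4
Reactants: 7 2,5-bis[(1R)-1,5,5-trimethyl-6-oxocyclohex-2-en-1-yl]hexanedioic acid
Product: 9 N1,N6-dimethoxy-N1,N6-dimethyl-2,5-bis[(1R)-1,5,5-trimethyl-6-oxocyclohex-2-en-1-yl]hexanediamide, via diacid dichloride 8 (not isolated)
Conditions: (COCl)2, DMF (cat.), CH2Cl2, 0 → 25 °C; then MeNH(OMe)·HCl, pyridine, CH2Cl2, 0 °C
Reagents that add atoms: N,O-dimethylhydroxylamine hydrochloride, CNOC.Cl
Why: Acid chloride formation followed by amide formation (Weinreb amide synthesis); the acid chloride is chosen because each carboxyl group sits on a tertiary carbon next to a quaternary one and would react slowly with milder coupling agents.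

Step 5
Reactants: 9 N1,N6-dimethoxy-N1,N6-dimethyl-2,5-bis[(1R)-1,5,5-trimethyl-6-oxocyclohex-2-en-1-yl]hexanediamide; 10 vinylmagnesium bromide (6 equiv)
Product: 11 4,7-bis[(1R)-1,5,5-trimethyl-6-oxocyclohex-2-en-1-yl]deca-1,9-diene-3,8-dione
Conditions: THF, −20 → 0 °C; inverse quench into cold 1 M HCl
Reagents that add atoms: none
Why: Grignard addition to an N-methoxy-N-methylamide stops at the chelated tetrahedral intermediate, which releases the vinyl ketone only on quench; the ring ketone, flanked by two fully substituted carbons, is not attacked at 0 °C, and the acidic inverse quench keeps the liberated hydroxylamine from adding to the enone.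

Step 6
Reactants: 11 4,7-bis[(1R)-1,5,5-trimethyl-6-oxocyclohex-2-en-1-yl]deca-1,9-diene-3,8-dione
Product: 12 11,11'-bi(5ξ-hydroxy-12-nordrim-1-en-8-one) (10β-methyl; epimers at C5 and C9)
Conditions: SmI2 (6 equiv), HMPA, t-BuOH, THF, −78 → 0 °C
Reagents that add atoms: none
Why: SmI2-mediated ketyl–olefin reductive cyclisation; C5 is joined to the terminal carbon C6 of the vinyl ketone in a polarity-matched 6-endo closure (nucleophilic ketyl carbon, enone β-carbon), and the resulting α-keto radical is reduced to the samarium enolate and protonated. The new C5 carbinol centres are not controlled and are removed in step 7.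

Step 7
Reactants: 12 11,11'-bi(5ξ-hydroxy-12-nordrim-1-en-8-one)
Product: 13 11,11'-bi(12-nordrima-1,5-dien-8-one) (10β-methyl; C9 epimers)
Conditions: SOCl2, pyridine, CH2Cl2, 0 °C
Reagents that add atoms: none
Why: Dehydration of a tertiary alcohol through its chlorosulfite with pyridine as base; C4 and C10 carry no hydrogen, so a proton can only be lost from C6 and the alkene can only form at C5=C6. Base-mediated elimination is preferred to acid so that a free C5 cation, and with it methyl migration from C4 or C10, is avoided.

Step 8
Reactants: 13 11,11'-bi(12-nordrima-1,5-dien-8-one)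
Product: 14 11,11'-bi(12-nor-5α-driman-8-one) ((5S,10S) in each half; C9 epimers)
Conditions: H2 (3 atm), 10% Pd/C, EtOAc, 25 °C
Reagents that add atoms: none
Why: Heterogeneous catalytic hydrogenation; the C1=C2 bond is reduced readily, and the hindered C5=C6 bond takes up hydrogen from the α face, opposite the angular C10 methyl group, which sets 5α-H and the trans ring fusion (the usual outcome for 4,4,10-trimethyl-Δ5-octalins). The ketone is inert under these conditions.

Step 9
Reactants: 14 11,11'-bi(12-nor-5α-driman-8-one)
Product: 16 11,11'-bi(12-nor-5α-drim-6-en-8-one), via bis(trimethylsilyl enol ether) 15 (not isolated)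
Conditions: LiN(iPr)2, Me3SiCl, THF, −78 °C; then Pd(OAc)2 (20 mol %), O2 (1 atm), DMSO, 25 °C
Reagents that add atoms: none
Why: Saegusa–Ito oxidation; kinetic deprotonation with in situ silylation occurs at the C7 methylene and not at the hindered C9 methine, and Pd(OAc)2-mediated dehydrosilylation then places the alkene at C6=C7. The purpose is to take the C7 hydrogens out of competition in step 10.

Step 10
Reactants: 16 11,11'-bi(12-nor-5α-drim-6-en-8-one)
Product: 18 11,11'-bi(12-nor-5α-drima-6,8-dien-8-yl trifluoromethanesulfonate), via dilithium bis(dienolate) 17 (not isolated)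
Conditions: LiN(iPr)2, THF, −78 °C; then PhNTf2, −78 → 0 °C
Reagents that add atoms: N-phenylbis(trifluoromethanesulfonimide), O=S(=O)(N(c1ccccc1)S(=O)(=O)C(F)(F)F)C(F)(F)F
Why: Kinetic deprotonation of a cyclohexenone occurs at the α' position, here C9–H, and the cross-conjugated dienolate is trapped on oxygen; with C7 already sp2 the enol triflate double bond can only be C8=C9, and both C9 epimers converge on the same dienolate. γ-Deprotonation at C5 is the slower, equilibrating pathway and is suppressed at −78 °C.

Step 11
Reactants: 18 11,11'-bi(12-nor-5α-drima-6,8-dien-8-yl trifluoromethanesulfonate)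
Product: 19 11,11'-bi(5α-drima-6,8-diene)
Conditions: MeMgBr (3 equiv), Fe(acac)3 (10 mol %), THF–NMP, −30 → 0 °C
Reagents that add atoms: methylmagnesium bromide, C[Mg]Br
Why: Iron-catalysed Kumada-type cross-coupling of an alkenyl triflate with a methyl Grignard reagent; it runs at low temperature, accepts the hindered fully substituted position, and cannot alter the alkene positions fixed by the triflate.

Step 12
Reactants: 19 11,11'-bi(5α-drima-6,8-diene)
Product: 20 11,11'-bi(drim-8-ene), (5S,10S,5'S,10'S)
Conditions: 2-O2NC6H4SO2NHNH2 (excess), Et3N, CH2Cl2, 25 °C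
Reagents that add atoms: none
Why: Diimide reduction; two hydrogens are transferred in a concerted syn fashion to a single C=C, so only 1,2-reduction is possible, and the rate falls steeply with substitution. The cis-disubstituted C6=C7 bond should be reduced while the tetrasubstituted C8=C9 bond stays in place, and no metal hydride is present that could move it.

## Compound list

1 | ketoisophorone (2,6,6-trimethylcyclohex-2-ene-1,4-dione) | CC1=CC(=O)CC(C)(C)C1=O | starting material
2 | (4S)-4-hydroxy-2,6,6-trimethylcyclohex-2-en-1-one | CC1=C[C@@H](O)CC(C)(C)C1=O | intermediate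
3 | adipoyl chloride | ClC(=O)CCCCC(Cl)=O | starting material
4 | bis[(1S)-3,5,5-trimethyl-4-oxocyclohex-2-en-1-yl] hexanedioate | CC1=C[C@@H](OC(=O)CCCCC(=O)O[C@@H]2C=C(C)C(=O)C(C)(C)C2)CC(C)(C)C1=O | intermediate
5 | 1,6-bis(trimethylsilyloxy)-1,6-bis{[(1S)-3,5,5-trimethyl-4-oxocyclohex-2-en-1-yl]oxy}hexa-1,5-diene | CC1=C[C@@H](OC(O[Si](C)(C)C)=CCCC=C(O[Si](C)(C)C)O[C@@H]2C=C(C)C(=O)C(C)(C)C2)CC(C)(C)C1=O | intermediate (not isolated)
6 | bis(trimethylsilyl) 2,5-bis[(1R)-1,5,5-trimethyl-6-oxocyclohex-2-en-1-yl]hexanedioate | C[Si](C)(C)OC(=O)C(CCC(C(=O)O[Si](C)(C)C)[C@@]1(C)C=CCC(C)(C)C1=O)[C@@]1(C)C=CCC(C)(C)C1=O | intermediate (not isolated)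
7 | 2,5-bis[(1R)-1,5,5-trimethyl-6-oxocyclohex-2-en-1-yl]hexanedioic acid | OC(=O)C(CCC(C(=O)O)[C@@]1(C)C=CCC(C)(C)C1=O)[C@@]1(C)C=CCC(C)(C)C1=O | intermediate
8 | 2,5-bis[(1R)-1,5,5-trimethyl-6-oxocyclohex-2-en-1-yl]hexanedioyl dichloride | ClC(=O)C(CCC(C(Cl)=O)[C@@]1(C)C=CCC(C)(C)C1=O)[C@@]1(C)C=CCC(C)(C)C1=O | intermediate (not isolated)
9 | N1,N6-dimethoxy-N1,N6-dimethyl-2,5-bis[(1R)-1,5,5-trimethyl-6-oxocyclohex-2-en-1-yl]hexanediamide | CON(C)C(=O)C(CCC(C(=O)N(C)OC)[C@@]1(C)C=CCC(C)(C)C1=O)[C@@]1(C)C=CCC(C)(C)C1=O | intermediate
10 | vinylmagnesium bromide | C=C[Mg]Br | starting material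
11 | 4,7-bis[(1R)-1,5,5-trimethyl-6-oxocyclohex-2-en-1-yl]deca-1,9-diene-3,8-dione | C=CC(=O)C(CCC(C(=O)C=C)[C@@]1(C)C=CCC(C)(C)C1=O)[C@@]1(C)C=CCC(C)(C)C1=O | intermediate
12 | 11,11'-bi(5ξ-hydroxy-12-nordrim-1-en-8-one), 10β-methyl | C(CC1C(=O)CCC2(O)C(C)(C)CC=C[C@]12C)C1C(=O)CCC2(O)C(C)(C)CC=C[C@]12C | intermediate
13 | 11,11'-bi(12-nordrima-1,5-dien-8-one), 10β-methyl | C(CC1C(=O)CC=C2C(C)(C)CC=C[C@]12C)C1C(=O)CC=C2C(C)(C)CC=C[C@]12C | intermediate
14 | 11,11'-bi(12-nor-5α-driman-8-one), (5S,10S) in each half | C(CC1C(=O)CC[C@H]2C(C)(C)CCC[C@]12C)C1C(=O)CC[C@H]2C(C)(C)CCC[C@]12C | intermediate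
15 | 11,11'-bi(8-trimethylsilyloxy-12-nor-5α-drim-7-ene) | C(CC1C(O[Si](C)(C)C)=CC[C@H]2C(C)(C)CCC[C@]12C)C1C(O[Si](C)(C)C)=CC[C@H]2C(C)(C)CCC[C@]12C | intermediate (not isolated)
16 | 11,11'-bi(12-nor-5α-drim-6-en-8-one), 10β-methyl | C(CC1C(=O)C=C[C@H]2C(C)(C)CCC[C@]12C)C1C(=O)C=C[C@H]2C(C)(C)CCC[C@]12C | intermediate
17 | dilithium 11,11'-bi(12-nor-5α-drima-6,8-dien-8-olate) | C(CC1=C(O[Li])C=C[C@H]2C(C)(C)CCC[C@]12C)C1=C(O[Li])C=C[C@H]2C(C)(C)CCC[C@]12C | intermediate (not isolated)
18 | 11,11'-bi(12-nor-5α-drima-6,8-dien-8-yl trifluoromethanesulfonate) | C(CC1=C(OS(=O)(=O)C(F)(F)F)C=C[C@H]2C(C)(C)CCC[C@]12C)C1=C(OS(=O)(=O)C(F)(F)F)C=C[C@H]2C(C)(C)CCC[C@]12C | intermediate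
19 | 11,11'-bi(5α-drima-6,8-diene), 10β-methyl | C(CC1=C(C)C=C[C@H]2C(C)(C)CCC[C@]12C)C1=C(C)C=C[C@H]2C(C)(C)CCC[C@]12C | intermediate
20 | 11,11'-bi(drim-8-ene), (5S,10S,5'S,10'S) | CC1=C(CCC2=C(C)CC[C@H]3C(C)(C)CCC[C@]23C)[C@@]2(C)CCCC(C)(C)[C@@H]2CC1 | target

## Step count and least certain steps

Total: 12 steps. Longest linear sequence: 12 steps from ketoisophorone 1 (the route is linear; 3 and 10 are commercial reagents).

Step 3 (key step). The likely failures are three. The base may remove the γ-hydrogen at C2 of the enone instead of an ester α-hydrogen. The ester enolate may close onto C1 in a conjugate addition before it is silylated. The shift itself may be slow, because the receiving alkene carbon carries the acyl group, so that the ketene acetal decays or only one half rearranges. All three arise from the enone, so the fallback removes the ring carbonyl before the rearrangement. Starting from 4, Luche reduction (NaBH4, CeCl3·7H2O, MeOH, 0 °C) of both ring ketones gives bis[(1S)-4-hydroxy-3,5,5-trimethylcyclohex-2-en-1-yl] hexanedioate F1. Silylation (t-BuMe2SiOTf, 2,6-lutidine) gives bis[(1S)-4-(tert-butyldimethylsilyloxy)-3,5,5-trimethylcyclohex-2-en-1-yl] hexanedioate F2. Ireland–Claisen rearrangement of this ordinary cyclohex-2-enyl ester under the conditions of step 3 gives 2,5-bis[(1R)-6-(tert-butyldimethylsilyloxy)-1,5,5-trimethylcyclohex-2-en-1-yl]hexanedioic acid F3. The conditions of step 4 convert it into the bis(N-methoxy-N-methylamide) F4. The silyl ethers are kept until this point so that the C5 hydroxyl cannot lactonise onto C8. Bu4NF then gives the bis(hydroxy amide) F5, and oxidation with Dess–Martin periodinane returns to 9.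

Step 6. The vinyl ketone is reduced more easily than the hindered ring ketone, so simple saturation of the enone or intermolecular coupling may outrun ring closure. The fallback builds ring B by polar addition and metathesis. Starting from 9, excess vinylmagnesium bromide with anhydrous CeCl3 (THF, 0 → 25 °C) adds to both the amide and the non-enolisable C5 ketone and gives 4,7-bis[(1R)-6-ethenyl-6-hydroxy-1,5,5-trimethylcyclohex-2-en-1-yl]deca-1,9-diene-3,8-dione F6. Ring-closing metathesis with the second-generation Hoveyda–Grubbs catalyst gives 11,11'-bi(5ξ-hydroxy-12-nordrima-1,6-dien-8-one) F7. Hydrogenation (H2, Pd/C) of C6=C7 and C1=C2 gives 11,11'-bi(5ξ-hydroxy-12-nordriman-8-one) F8. Dehydration as in step 7 gives 11,11'-bi(12-nordrim-5-en-8-one) F9, and hydrogenation as in step 8 rejoins the route at 14.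

Step 8. Facial selectivity may be poor for the C9 epimer whose side chain lies axially on the α face, the hindered trisubstituted alkene may take up hydrogen slowly, and the alkene may first migrate into conjugation, which would scramble C5. The fallback uses a radical mechanism that ends at the thermodynamically preferred ring fusion. Starting from 13, hydrogen-atom-transfer hydrogenation (Mn(dpm)3, PhSiH3, t-BuOOH, i-PrOH) forms the tertiary C5 radical, which accepts hydrogen axially and gives 11,11'-bi(12-nor-5α-drim-1-en-8-one) F10. Brief hydrogenation of the remaining C1=C2 bond over Pd/C then gives 14.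

Step 10. The hindered C9 hydrogen may be removed slowly, and competing γ-deprotonation at C5 would erode the ring-fusion configuration. The fallback places the methyl group by carbonyl addition instead of enolate chemistry. Starting from 16, MeLi with CeCl3 adds to the C8 carbonyl and gives 11,11'-bi(5α-drim-6-en-8ξ-ol) F11. Dehydration with the Burgess reagent, for which C9–H is the only ring hydrogen next to C8, gives the diene 19.

Step 12. Hydrogen transfer to the C6=C7 bond inside the hindered diene may be slow and stop at partial conversion, and prolonged reaction times invite hydrogen shifts within the diene. The fallback avoids the diene altogether, at the price of weaker regiocontrol. Starting from 14, thermodynamic enol triflation (Tf2O, 2,6-di-tert-butyl-4-methylpyridine, CH2Cl2) toward the more substituted side gives 11,11'-bi(12-nor-5α-drim-8-en-8-yl trifluoromethanesulfonate) F12. Coupling with MeMgBr and Fe(acac)3 as in step 11 gives 20 directly.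

## Further compounds

F1 | step 3 | bis[(1S)-4-hydroxy-3,5,5-trimethylcyclohex-2-en-1-yl] hexanedioate | CC1=C[C@@H](OC(=O)CCCCC(=O)O[C@@H]2C=C(C)C(O)C(C)(C)C2)CC(C)(C)C1O
F2 | step 3 | bis[(1S)-4-(tert-butyldimethylsilyloxy)-3,5,5-trimethylcyclohex-2-en-1-yl] hexanedioate | CC1=C[C@@H](OC(=O)CCCCC(=O)O[C@@H]2C=C(C)C(O[Si](C)(C)C(C)(C)C)C(C)(C)C2)CC(C)(C)C1O[Si](C)(C)C(C)(C)C
F3 | step 3 | 2,5-bis[(1R)-6-(tert-butyldimethylsilyloxy)-1,5,5-trimethylcyclohex-2-en-1-yl]hexanedioic acid | OC(=O)C(CCC(C(=O)O)[C@@]1(C)C=CCC(C)(C)C1O[Si](C)(C)C(C)(C)C)[C@@]1(C)C=CCC(C)(C)C1O[Si](C)(C)C(C)(C)C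
F4 | step 3 | N1,N6-dimethoxy-N1,N6-dimethyl-2,5-bis[(1R)-6-(tert-butyldimethylsilyloxy)-1,5,5-trimethylcyclohex-2-en-1-yl]hexanediamide | CON(C)C(=O)C(CCC(C(=O)N(C)OC)[C@@]1(C)C=CCC(C)(C)C1O[Si](C)(C)C(C)(C)C)[C@@]1(C)C=CCC(C)(C)C1O[Si](C)(C)C(C)(C)C
F5 | step 3 | N1,N6-dimethoxy-N1,N6-dimethyl-2,5-bis[(1R)-6-hydroxy-1,5,5-trimethylcyclohex-2-en-1-yl]hexanediamide | CON(C)C(=O)C(CCC(C(=O)N(C)OC)[C@@]1(C)C=CCC(C)(C)C1O)[C@@]1(C)C=CCC(C)(C)C1O
F6 | step 6 | 4,7-bis[(1R)-6-ethenyl-6-hydroxy-1,5,5-trimethylcyclohex-2-en-1-yl]deca-1,9-diene-3,8-dione | C=CC(=O)C(CCC(C(=O)C=C)[C@@]1(C)C=CCC(C)(C)C1(O)C=C)[C@@]1(C)C=CCC(C)(C)C1(O)C=C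
F7 | step 6 | 11,11'-bi(5ξ-hydroxy-12-nordrima-1,6-dien-8-one), 10β-methyl | C(CC1C(=O)C=CC2(O)C(C)(C)CC=C[C@]12C)C1C(=O)C=CC2(O)C(C)(C)CC=C[C@]12C
F8 | step 6 | 11,11'-bi(5ξ-hydroxy-12-nordriman-8-one), 10β-methyl | C(CC1C(=O)CCC2(O)C(C)(C)CCC[C@]12C)C1C(=O)CCC2(O)C(C)(C)CCC[C@]12C
F9 | step 6 | 11,11'-bi(12-nordrim-5-en-8-one), 10β-methyl | C(CC1C(=O)CC=C2C(C)(C)CCC[C@]12C)C1C(=O)CC=C2C(C)(C)CCC[C@]12C
F10 | step 8 | 11,11'-bi(12-nor-5α-drim-1-en-8-one), 10β-methyl | C(CC1C(=O)CC[C@H]2C(C)(C)CC=C[C@]12C)C1C(=O)CC[C@H]2C(C)(C)CC=C[C@]12C
F11 | step 10 | 11,11'-bi(5α-drim-6-en-8ξ-ol), 10β-methyl | C(CC1C(C)(O)C=C[C@H]2C(C)(C)CCC[C@]12C)C1C(C)(O)C=C[C@H]2C(C)(C)CCC[C@]12C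
F12 | step 12 | 11,11'-bi(12-nor-5α-drim-8-en-8-yl trifluoromethanesulfonate) | C(CC1=C(OS(=O)(=O)C(F)(F)F)CC[C@H]2C(C)(C)CCC[C@]12C)C1=C(OS(=O)(=O)C(F)(F)F)CC[C@H]2C(C)(C)CCC[C@]12C
A1 | alternative 1 | 11,11'-bi(drim-8-ene)-6,6'-dicarbaldehyde | CC1=C(CCC2=C(C)C[C@H](C=O)[C@H]3C(C)(C)CCC[C@]23C)[C@@]2(C)CCCC(C)(C)[C@@H]2[C@@H](C=O)C1
A2 | alternative 2 | 1,2-bis(9-hydroxy-11-nordriman-9-yl)ethyne | C[C@@H]1CC[C@H]2C(C)(C)CCC[C@]2(C)[C@]1(O)C#C[C@]1(O)[C@H](C)CC[C@H]2C(C)(C)CCC[C@]12C
A3 | alternative 2 | 11-nordriman-9-one (trans-fused, 5α-H, 10β-methyl) | C[C@@H]1CC[C@H]2C(C)(C)CCC[C@]2(C)C1=O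
A4 | alternative 3 | 5,5'-(ethane-1,2-diyl)bis(4a,6-dimethyl-4,4a,7,8-tetrahydronaphthalen-2(3H)-one) | CC1=C(CCC2=C(C)CCC3=CC(=O)CC[C@]23C)[C@@]2(C)CCC(=O)C=C2CC1
A5 | alternative 3 | 3,3'-(ethane-1,2-diyl)bis(2,4-dimethylcyclohex-2-en-1-one) | CC1CCC(=O)C(C)=C1CCC1=C(C)C(=O)CCC1C
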